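**Retrosynthetic overview**
1. The target is the bis-(Z,Z)-dienoate made last by cis-selective semi-reduction of both triple bonds of the bis-(Z)-enyne macrodiolide 21.
2. The 20-membered ring (the last ring formed) is closed by lactonization of seco acid 20 at the α-methyl (Z)-enynoic acid.
3. The chain of 20 comes from one alkynol, 10, used twice in Sonogashira couplings with (Z)-β-iodoacrylates (PMB ester 15, and acid 17 after esterification).
4. Alkynol 10 comes from Ohira–Bestmann alkynylation of lactol 9, made by hydroformylation of homoallylic alcohol 7; Brown (Z)-crotylation of aldehyde 5 sets both stereocentres.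
5. The oxazole ring is formed first (van Leusen, step 1) and carried through 10 into both halves.

Assumption: the geometry and configuration written in the SMILES (Z at all four ring C=C, R at all four stereocentres) are taken as the target; compounds 1, 2, 11, 17 and (−)-Ipc2BOMe are bought. This route has not been run; conditions are proposed from standard practice.

**Route**

Step 1
Reactants: 1 p-toluenesulfonylmethyl isocyanide (TosMIC); 2 3-(tert-butyldimethylsilyloxy)propanal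
Product: 3 5-[2-(tert-butyldimethylsilyloxy)ethyl]-1,3-oxazole
Conditions: K2CO3, MeOH, reflux
Reagents that add atoms: none
Why: van Leusen oxazole synthesis, in which the TosMIC anion adds to the aldehyde, the oxazoline closes and loses sulfinate, so the aldehyde carbon becomes C5 of a 2,4-unsubstituted oxazole (no stereocentre).

Step 2
Reactants: 3 5-[2-(tert-butyldimethylsilyloxy)ethyl]-1,3-oxazole
Product: 4 2-(1,3-oxazol-5-yl)ethanol
Conditions: HCl (cat.), MeOH, rt
Reagents that add atoms: none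
Why: acid-catalysed methanolysis of a primary silyl ether, which the weakly basic oxazole tolerates.

Step 3
Reactants: 4 2-(1,3-oxazol-5-yl)ethanol
Product: 5 2-(1,3-oxazol-5-yl)acetaldehyde
Conditions: Dess–Martin periodinane, CH2Cl2, 0 °C to rt; filtered cold and used at once
Reagents that add atoms: none
Why: Dess–Martin oxidation is non-basic and stops at the aldehyde, which limits enolisation of this sensitive heteroarylacetaldehyde.

Step 4
Reactants: 5 2-(1,3-oxazol-5-yl)acetaldehyde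
Product: 7 (2R,3R)-3-methyl-1-(1,3-oxazol-5-yl)pent-4-en-2-ol, via borinate ester 6 (not isolated)
Conditions: (−)-(Z)-crotyl-B(Ipc)2 [from cis-2-butene, n-BuLi, KOtBu, (−)-Ipc2BOMe, BF3·OEt2], THF, −78 °C; then NaOH, H2O2, 0 °C to rt
Reagents that add atoms: (−)-(Z)-crotyldiisopinocampheylborane, C/C=C\CB([C@@H]1C[C@@H]2C[C@@H](C2(C)C)[C@H]1C)[C@@H]1C[C@@H]2C[C@@H](C2(C)C)[C@H]1C
Why: Brown crotylboration through a closed chair (Zimmerman–Traxler) transition state, where the Z-crotyl unit gives the syn pair and the isopinocampheyl groups derived from (+)-α-pinene select the aldehyde face that gives 2R, so both stereocentres (C9 and C8 of each half) are set as R,R.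

Step 5
Reactants: 7 (2R,3R)-3-methyl-1-(1,3-oxazol-5-yl)pent-4-en-2-ol
Product: 9 (5R,6R)-5-methyl-6-(1,3-oxazol-5-ylmethyl)oxan-2-ol (anomer mixture), via hydroxy aldehyde 8 (not isolated)
Conditions: Rh(acac)(CO)2 (1 mol %), BIPHEPHOS (3 mol %), CO/H2 (1:1, 5 bar), THF, 60 °C
Reagents that add atoms: carbon monoxide, [C-]#[O+]
Why: bisphosphite-modified rhodium hydroformylation of the α-branched terminal alkene is linear-selective and the resulting δ-hydroxy aldehyde closes to the six-membered lactol, leaving both stereocentres untouched.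

Step 6
Reactants: 9 (5R,6R)-5-methyl-6-(1,3-oxazol-5-ylmethyl)oxan-2-ol
Product: 10 (2R,3R)-3-methyl-1-(1,3-oxazol-5-yl)hept-6-yn-2-ol
Conditions: dimethyl (1-diazo-2-oxopropyl)phosphonate, K2CO3, MeOH, 0 °C to rt
Reagents that add atoms: dimethyl (1-diazo-2-oxopropyl)phosphonate, CC(=O)C(=[N+]=[N-])P(=O)(OC)OC
Why: Ohira–Bestmann (Seyferth–Gilbert) homologation of the open-chain aldehyde form of the lactol gives the terminal alkyne and frees the secondary alcohol under base mild enough for the oxazole C2–H (the aldehyde α-carbon is a CH2, so nothing can epimerise).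

Step 7
Reactants: 11 propargyl alcohol
Product: 13 (Z)-3-iodo-2-methylprop-2-en-1-ol, via vinylmagnesium chelate 12 (not isolated)
Conditions: MeMgBr (3 equiv), CuI (10 mol %), THF, −10 °C to rt; then I2, −78 to 0 °C
Reagents that add atoms: MeMgBr, C[Mg]Br; iodine, II
Why: alkoxide-directed copper-catalysed anti-carbomagnesiation gives the five-membered vinylmagnesium chelate, and iodinolysis with retention fixes iodine cis to CH2OH (Z).

Step 8
Reactants: 13 (Z)-3-iodo-2-methylprop-2-en-1-ol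
Product: 14 (Z)-3-iodo-2-methylprop-2-enoic acid
Conditions: TEMPO (cat.), PhI(OAc)2, MeCN/H2O, rt, dark
Reagents that add atoms: water, O
Why: oxoammonium (TEMPO) oxidation takes the primary allylic alcohol through the aldehyde hydrate to the acid without touching the vinyl iodide or its geometry.

Step 9
Reactants: 14 (Z)-3-iodo-2-methylprop-2-enoic acid
Product: 15 4-methoxybenzyl (Z)-3-iodo-2-methylprop-2-enoate
Conditions: 4-methoxybenzyl chloride, K2CO3, DMF, rt, dark
Reagents that add atoms: 4-methoxybenzyl chloride, COc1ccc(CCl)cc1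
Why: SN2 O-alkylation of the carboxylate needs no acyl activation, so the Z-iodoalkene cannot isomerise, and the PMB ester is later removable by acid.

Step 10
Reactants: 10 (2R,3R)-3-methyl-1-(1,3-oxazol-5-yl)hept-6-yn-2-ol; 15 4-methoxybenzyl (Z)-3-iodo-2-methylprop-2-enoate
Product: 16 4-methoxybenzyl (2Z,8R,9R)-9-hydroxy-2,8-dimethyl-10-(1,3-oxazol-5-yl)dec-2-en-4-ynoate
Conditions: Pd(PPh3)2Cl2 (5 mol %), CuI (10 mol %), Et3N, THF, rt, degassed
Reagents that add atoms: none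
Why: Sonogashira coupling of the terminal alkyne with the β-iodoenoate proceeds with retention of the Z geometry and tolerates the free alcohol and the oxazole.

Step 11
Reactants: 16 4-methoxybenzyl (2Z,8R,9R)-9-hydroxy-2,8-dimethyl-10-(1,3-oxazol-5-yl)dec-2-en-4-ynoate; 17 (Z)-3-iodoprop-2-enoic acid
Product: 18 4-methoxybenzyl (2Z,8R,9R)-9-{[(Z)-3-iodoprop-2-enoyl]oxy}-2,8-dimethyl-10-(1,3-oxazol-5-yl)dec-2-en-4-ynoate
Conditions: DCC, DMAP (cat.), CH2Cl2, −20 to 0 °C, dark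
Reagents that add atoms: none
Why: Steglich esterification acylates on oxygen with retention at the carbinol, and low temperature with little DMAP suppresses Z-to-E scrambling of the iodoacrylate by addition–elimination.

Step 12
Reactants: 18 4-methoxybenzyl (2Z,8R,9R)-9-{[(Z)-3-iodoprop-2-enoyl]oxy}-2,8-dimethyl-10-(1,3-oxazol-5-yl)dec-2-en-4-ynoate; 10 (2R,3R)-3-methyl-1-(1,3-oxazol-5-yl)hept-6-yn-2-ol
Product: 19 4-methoxybenzyl (2Z,8R,9R)-9-{[(2Z,8R,9R)-9-hydroxy-8-methyl-10-(1,3-oxazol-5-yl)dec-2-en-4-ynoyl]oxy}-2,8-dimethyl-10-(1,3-oxazol-5-yl)dec-2-en-4-ynoate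
Conditions: Pd(PPh3)2Cl2 (5 mol %), CuI (10 mol %), Et3N, THF, rt, degassed
Reagents that add atoms: none
Why: a second Sonogashira coupling is clean because 18 carries one vinyl iodide and no free alkyne while 10 carries one alkyne and no halide; geometry is retained.

Step 13
Reactants: 19 the hydroxy bis-enyne PMB ester named in step 12
Product: 20 (2Z,8R,9R)-9-{[(2Z,8R,9R)-9-hydroxy-8-methyl-10-(1,3-oxazol-5-yl)dec-2-en-4-ynoyl]oxy}-2,8-dimethyl-10-(1,3-oxazol-5-yl)dec-2-en-4-ynoic acid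
Conditions: TFA, anisole, CH2Cl2, 0 °C
Reagents that add atoms: none
Why: acidolysis of the PMB ester through the stabilised benzyl cation (trapped by anisole, Friedel–Crafts) frees the acid without base, leaving the secondary ester, the enynes and the oxazoles intact.

Step 14
Reactants: 20 the seco acid named in step 13
Product: 21 (3Z,9R,10R,13Z,19R,20R)-3,9,19-trimethyl-10,20-bis(1,3-oxazol-5-ylmethyl)-1,11-dioxacycloicosa-3,13-diene-5,15-diyne-2,12-dione
Conditions: 2-methyl-6-nitrobenzoic anhydride (MNBA), Et3N, DMAP (cat.), CH2Cl2 (1 mM, slow addition), rt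
Reagents that add atoms: none
Why: Shiina macrolactonization via a mixed anhydride at room temperature and high dilution closes the 20-membered ring on oxygen (carbinol retained), and the α-methyl group on the activated Z-acid disfavours isomerisation by conjugate addition.

Step 15
Reactants: 21 the bis-enyne macrodiolide named in step 14
Product: 22 (3Z,5Z,9R,10R,13Z,15Z,19R,20R)-3,9,19-trimethyl-10,20-bis(1,3-oxazol-5-ylmethyl)-1,11-dioxacycloicosa-3,5,13,15-tetraene-2,12-dione (CNP0128396.1)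
Conditions: Zn dust activated with Cu(OAc)2 and AgNO3, MeOH/H2O, rt, dark, argon
Reagents that add atoms: none
Why: Boland-type activated-zinc reduction delivers two hydrogens cis to conjugated alkynes only, giving the 5Z and 15Z alkenes without over-reduction or attack on the esters and oxazoles.

**Compound list**
1 | p-toluenesulfonylmethyl isocyanide (TosMIC) | Cc1ccc(cc1)S(=O)(=O)C[N+]#[C-] | starting material
2 | 3-(tert-butyldimethylsilyloxy)propanal | CC(C)(C)[Si](C)(C)OCCC=O | starting material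
3 | 5-[2-(tert-butyldimethylsilyloxy)ethyl]-1,3-oxazole | CC(C)(C)[Si](C)(C)OCCc1cnco1 | intermediate
4 | 2-(1,3-oxazol-5-yl)ethanol | OCCc1cnco1 | intermediate
5 | 2-(1,3-oxazol-5-yl)acetaldehyde | O=CCc1cnco1 | intermediate
6 | (2R,3R)-3-methyl-1-(1,3-oxazol-5-yl)pent-4-en-2-yl diisopinocampheylborinate | C=C[C@@H](C)[C@@H](Cc1cnco1)OB([C@@H]1C[C@@H]2C[C@@H](C2(C)C)[C@H]1C)[C@@H]1C[C@@H]2C[C@@H](C2(C)C)[C@H]1C | intermediate
7 | (2R,3R)-3-methyl-1-(1,3-oxazol-5-yl)pent-4-en-2-ol | C=C[C@@H](C)[C@@H](Cc1cnco1)O | intermediate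
8 | (4R,5R)-5-hydroxy-4-methyl-6-(1,3-oxazol-5-yl)hexanal | O=CCC[C@@H](C)[C@@H](Cc1cnco1)O | intermediate
9 | (5R,6R)-5-methyl-6-(1,3-oxazol-5-ylmethyl)oxan-2-ol (anomer mixture) | OC1CC[C@@H](C)[C@@H](Cc2cnco2)O1 | intermediate
10 | (2R,3R)-3-methyl-1-(1,3-oxazol-5-yl)hept-6-yn-2-ol | C#CCC[C@@H](C)[C@@H](Cc1cnco1)O | intermediate
11 | propargyl alcohol | C#CCO | starting material
12 | cyclic vinylmagnesium alkoxide (4-methyl-2,5-dihydro-1,2-oxamagnesole) | CC1=C[Mg]OC1 | intermediate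
13 | (Z)-3-iodo-2-methylprop-2-en-1-ol | OC/C(C)=C\I | intermediate
14 | (Z)-3-iodo-2-methylprop-2-enoic acid | OC(=O)/C(C)=C\I | intermediate
15 | 4-methoxybenzyl (Z)-3-iodo-2-methylprop-2-enoate | COc1ccc(COC(=O)/C(C)=C\I)cc1 | intermediate
16 | 4-methoxybenzyl (2Z,8R,9R)-9-hydroxy-2,8-dimethyl-10-(1,3-oxazol-5-yl)dec-2-en-4-ynoate | COc1ccc(COC(=O)/C(C)=C\C#CCC[C@@H](C)[C@@H](Cc2cnco2)O)cc1 | intermediate
17 | (Z)-3-iodoprop-2-enoic acid | OC(=O)/C=C\I | starting material
18 | 4-methoxybenzyl (2Z,8R,9R)-9-{[(Z)-3-iodoprop-2-enoyl]oxy}-2,8-dimethyl-10-(1,3-oxazol-5-yl)dec-2-en-4-ynoate | COc1ccc(COC(=O)/C(C)=C\C#CCC[C@@H](C)[C@@H](Cc2cnco2)OC(=O)/C=C\I)cc1 | intermediate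
19 | 4-methoxybenzyl (2Z,8R,9R)-9-{[(2Z,8R,9R)-9-hydroxy-8-methyl-10-(1,3-oxazol-5-yl)dec-2-en-4-ynoyl]oxy}-2,8-dimethyl-10-(1,3-oxazol-5-yl)dec-2-en-4-ynoate | COc1ccc(COC(=O)/C(C)=C\C#CCC[C@@H](C)[C@@H](Cc2cnco2)OC(=O)/C=C\C#CCC[C@@H](C)[C@@H](Cc2cnco2)O)cc1 | intermediate
20 | (2Z,8R,9R)-9-{[(2Z,8R,9R)-9-hydroxy-8-methyl-10-(1,3-oxazol-5-yl)dec-2-en-4-ynoyl]oxy}-2,8-dimethyl-10-(1,3-oxazol-5-yl)dec-2-en-4-ynoic acid | OC(=O)/C(C)=C\C#CCC[C@@H](C)[C@@H](Cc1cnco1)OC(=O)/C=C\C#CCC[C@@H](C)[C@@H](Cc1cnco1)O | intermediate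
21 | (3Z,9R,10R,13Z,19R,20R)-3,9,19-trimethyl-10,20-bis(1,3-oxazol-5-ylmethyl)-1,11-dioxacycloicosa-3,13-diene-5,15-diyne-2,12-dione | C/C1=C/C#CCC[C@@H](C)[C@@H](Cc2cnco2)OC(=O)/C=C\C#CCC[C@@H](C)[C@@H](Cc2cnco2)OC1=O | intermediate
22 | (3Z,5Z,9R,10R,13Z,15Z,19R,20R)-3,9,19-trimethyl-10,20-bis(1,3-oxazol-5-ylmethyl)-1,11-dioxacycloicosa-3,5,13,15-tetraene-2,12-dione | C/C1=C/C=C\CC[C@@H](C)[C@@H](Cc2cnco2)OC(=O)/C=C\C=C/CC[C@@H](C)[C@@H](Cc2cnco2)OC1=O | target

**Totals**
Total step count: 15. Longest linear sequence: 12 steps (steps 1–6, then 10–15); the linker branch (steps 7–9) joins at step 10.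

**Three steps most likely to fail, each with a fallback**

Step 4 (with the aldehyde from step 3): aldehyde 5 is enolisable and may self-condense before the crotylborane adds, costing yield and selectivity. The fallback sets the stereocentres before the oxazole exists; it sets out from 2 and comes back at 7. The same Brown (Z)-crotylation applied to the robust aldehyde 2 gives (3R,4R)-1-(tert-butyldimethylsilyloxy)-4-methylhex-5-en-3-ol F1; TBSOTf and 2,6-lutidine give (3R,4R)-1,3-bis(tert-butyldimethylsilyloxy)-4-methylhex-5-ene F2; HF·pyridine in THF/pyridine at 0 °C frees only the primary position to give (3R,4R)-3-(tert-butyldimethylsilyloxy)-4-methylhex-5-en-1-ol F3; Dess–Martin oxidation gives (3R,4R)-3-(tert-butyldimethylsilyloxy)-4-methylhex-5-enal F4; the van Leusen reaction of F4 with 1 (K2CO3, MeOH) gives 5-[(2R,3R)-2-(tert-butyldimethylsilyloxy)-3-methylpent-4-en-1-yl]-1,3-oxazole F5; Bu4NF in THF then returns 7.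

Step 14: the activated (Z)-enynoic acid may isomerise or oligomerise during lactonization. The fallback closes the ring by C–C coupling, so no Z-acid is activated within the long chain; it sets out from 10 and comes back at 21. Esterifying 10 with 14 (DCC, cat. DMAP) gives (2R,3R)-3-methyl-1-(1,3-oxazol-5-yl)hept-6-yn-2-yl (Z)-3-iodo-2-methylprop-2-enoate F6. Sonogashira coupling of F6, added slowly to 3–4 equivalents of 10 (excess recovered), gives (2R,3R)-3-methyl-1-(1,3-oxazol-5-yl)hept-6-yn-2-yl (2Z,8R,9R)-9-hydroxy-2,8-dimethyl-10-(1,3-oxazol-5-yl)dec-2-en-4-ynoate F7; this coupling is statistical, because F6 and F7 carry free alkynes of their own. Acylation of F7 with 17 as in step 11 gives (2R,3R)-3-methyl-1-(1,3-oxazol-5-yl)hept-6-yn-2-yl (2Z,8R,9R)-9-{[(Z)-3-iodoprop-2-enoyl]oxy}-2,8-dimethyl-10-(1,3-oxazol-5-yl)dec-2-en-4-ynoate F8. Intramolecular Sonogashira coupling of F8 (Pd(PPh3)4, CuI, Et3N, THF, 1 mM) gives 21.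

Step 15: two conjugated triple bonds must be reduced inside the macrocycle without over-reduction, stalling at the mono-reduced stage or Z-to-E drift. The fallback moves the reduction out of the ring; it sets out from 19 and comes back at 22. Activated zinc (Zn dust with Cu(OAc)2 and AgNO3, MeOH/H2O) on open-chain 19, where partly reduced material can be resubmitted, gives 4-methoxybenzyl (2Z,4Z,8R,9R)-9-{[(2Z,4Z,8R,9R)-9-hydroxy-8-methyl-10-(1,3-oxazol-5-yl)deca-2,4-dienoyl]oxy}-2,8-dimethyl-10-(1,3-oxazol-5-yl)deca-2,4-dienoate F9; TFA/anisole gives (2Z,4Z,8R,9R)-9-{[(2Z,4Z,8R,9R)-9-hydroxy-8-methyl-10-(1,3-oxazol-5-yl)deca-2,4-dienoyl]oxy}-2,8-dimethyl-10-(1,3-oxazol-5-yl)deca-2,4-dienoic acid F10; MNBA lactonization as in step 14 closes the ring onto the preformed dienes and gives 22.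

**Further compounds**
F1 | step 4 | (3R,4R)-1-(tert-butyldimethylsilyloxy)-4-methylhex-5-en-3-ol | C=C[C@@H](C)[C@@H](CCO[Si](C)(C)C(C)(C)C)O
F2 | step 4 | (3R,4R)-1,3-bis(tert-butyldimethylsilyloxy)-4-methylhex-5-ene | C=C[C@@H](C)[C@@H](CCO[Si](C)(C)C(C)(C)C)O[Si](C)(C)C(C)(C)C
F3 | step 4 | (3R,4R)-3-(tert-butyldimethylsilyloxy)-4-methylhex-5-en-1-ol | C=C[C@@H](C)[C@@H](CCO)O[Si](C)(C)C(C)(C)C
F4 | step 4 | (3R,4R)-3-(tert-butyldimethylsilyloxy)-4-methylhex-5-enal | C=C[C@@H](C)[C@@H](CC=O)O[Si](C)(C)C(C)(C)C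
F5 | step 4 | 5-[(2R,3R)-2-(tert-butyldimethylsilyloxy)-3-methylpent-4-en-1-yl]-1,3-oxazole | C=C[C@@H](C)[C@@H](Cc1cnco1)O[Si](C)(C)C(C)(C)C
F6 | step 14 | (2R,3R)-3-methyl-1-(1,3-oxazol-5-yl)hept-6-yn-2-yl (Z)-3-iodo-2-methylprop-2-enoate | C#CCC[C@@H](C)[C@@H](Cc1cnco1)OC(=O)/C(C)=C\I
F7 | step 14 | (2R,3R)-3-methyl-1-(1,3-oxazol-5-yl)hept-6-yn-2-yl (2Z,8R,9R)-9-hydroxy-2,8-dimethyl-10-(1,3-oxazol-5-yl)dec-2-en-4-ynoate | C#CCC[C@@H](C)[C@@H](Cc1cnco1)OC(=O)/C(C)=C\C#CCC[C@@H](C)[C@@H](Cc1cnco1)O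
F8 | step 14 | (2R,3R)-3-methyl-1-(1,3-oxazol-5-yl)hept-6-yn-2-yl (2Z,8R,9R)-9-{[(Z)-3-iodoprop-2-enoyl]oxy}-2,8-dimethyl-10-(1,3-oxazol-5-yl)dec-2-en-4-ynoate | C#CCC[C@@H](C)[C@@H](Cc1cnco1)OC(=O)/C(C)=C\C#CCC[C@@H](C)[C@@H](Cc1cnco1)OC(=O)/C=C\I
F9 | step 15 | 4-methoxybenzyl (2Z,4Z,8R,9R)-9-{[(2Z,4Z,8R,9R)-9-hydroxy-8-methyl-10-(1,3-oxazol-5-yl)deca-2,4-dienoyl]oxy}-2,8-dimethyl-10-(1,3-oxazol-5-yl)deca-2,4-dienoate | COc1ccc(COC(=O)/C(C)=C\C=C/CC[C@@H](C)[C@@H](Cc2cnco2)OC(=O)/C=C\C=C/CC[C@@H](C)[C@@H](Cc2cnco2)O)cc1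
F10 | step 15 | (2Z,4Z,8R,9R)-9-{[(2Z,4Z,8R,9R)-9-hydroxy-8-methyl-10-(1,3-oxazol-5-yl)deca-2,4-dienoyl]oxy}-2,8-dimethyl-10-(1,3-oxazol-5-yl)deca-2,4-dienoic acid | OC(=O)/C(C)=C\C=C/CC[C@@H](C)[C@@H](Cc1cnco1)OC(=O)/C=C\C=C/CC[C@@H](C)[C@@H](Cc1cnco1)O
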